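In a one-step world with a catalyst that lasts, halving E merely stretches the clock and the curve runs on to the same end, but here the noon run's last reading is 59.2% of its G, against 87.0% in the autumn run.

| flask | G | L | E | time |
|---|---|---|---|---|
| autumn | 0.800 M | 0.960 M | 0.0160 M |  |
| spring | 0.400 M | 0.560 M | 0.0160 M |  |
| noon | 0.800 M | 0.960 M | 0.00800 M |  |
| winter | 2.40 M | 0.960 M | 0.0160 M | 25 h |

| run | time / h | [X] / M |
|---|---|---|
| autumn run | 3.1 | 0.298 |
| autumn run | 6.2 | 0.480 |
| autumn run | 9.4 | 0.561 |
| autumn run | 12 | 0.615 |
| autumn run | 16 | 0.668 |
| autumn run | 19 | 0.677 |
| autumn run | 22 | 0.668 |
| autumn run | 25 | 0.696 |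
| spring run | 3.1 | 0.177 |
| spring run | 6.2 | 0.265 |
| spring run | 9.4 | 0.328 |
| spring run | 12 | 0.352 |
| spring run | 16 | 0.382 |
| spring run | 19 | 0.386 |
| spring run | 22 | 0.384 |
| spring run | 25 | 0.404 |
| noon run | 3.1 | 0.167 |
| noon run | 6.2 | 0.296 |
| noon run | 9.4 | 0.346 |
| noon run | 12 | 0.391 |
| noon run | 16 | 0.439 |
| noon run | 19 | 0.454 |
| noon run | 22 | 0.455 |
| noon run | 25 | 0.474 |

(each reading ± 0.006 M)

- order of the initial rate in [E], near the charge of the autumn run, the rate being that where two percent of its G are X
- the spring run starts with 0.400 M less of G and of L than the autumn run, and with no X. Compared where both hold the same amount of G, once fifteen percent of what the spring run was charged with has turned into X, is the spring run faster, slower or alike (within a tenth)?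
- X in the winter run at 25 h, as a share of the G charged

- Overall: G + L -> X, with E as catalyst.
- Constant volume, constant temperature.
- A reading of a species includes what of it is bound.
- An order is taken over about fifteen percent of the charge, up and down.

I order the clocks from fast to slow. In the autumn run, one turnover of E takes

0.166 h (E charged over the mean rate to the first reading).

Next comes the life of E, which I read from the noon run, taking its last reading as the plateau:

7.18 h.

A turnover in the autumn run is far shorter than that life read from the noon run, so I freeze the share of each catalyst form and let the rate follow the E still alive. The slowest clock is the 25 h of the noon run, which is longer than the life and the turnover, so hardly any of the noon run's E is alive at the end on this reckoning.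

If the rate goes with live E and with the share left of the limiting reagent, the plateau measures one number, the reach, read in the autumn run as 2.04: the natural logarithm of the charge of the limiting reagent over what remains of it at the last reading. For the noon run,

0.898,

so the autumn reach is twice the noon reach, as the halved E suggests. The spring run's last reading stands at 101% of its G, which is its whole charge within the scatter and a greater share than the autumn run's, so the reach is not strictly frozen.

The winter run has the autumn E, and its L is less than its G, so L is the limiting reagent there. I carry the autumn reach over to L:

87.0% of L = 34.8% of G.

The forecast gives order 0.95, faster and 33%, a share below mine: “Catalyst life allows about 0.8 M, roughly 33%.”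

The simulation gives order 1.0, faster at a ratio of 1.6, and 31.1%, so the forecast stands on the order, on the comparison and on the share.

    E + G → EG (26.64 /M/h)
    EG + L → Jo (23.80 /M/h)
    Jo → X + E (33.91 /h)
    EG → Gu + G (0.1238 /h)
    2 L → Gy (0.04896 /M/h)

In the winter run, EG took up L and Jo released X and E with a constant of 33.9 /h, while over the same hours EG went to Gu with a constant of 0.124 /h and L went to Gy with a constant of 0.0490 /M/h. Read back through L, counting as spent just the L that became X, the winter share is a reach of 1.50, below the 2.04 read in the autumn run.

(The runs come from a simulation with constants of no real substance; the scatter is artificial.)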